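(All runs were generated by integration for substances that don't exist; scatter was added.)

The question put to the meeting was where the charge of this flask sits at 1.0 h, and how large that share is.

1. the species in which most of what was charged as starting complex, at 1.0 h sits (side product B / complex with two exchanged / starting complex / side product A / complex with three exchanged / complex with one exchanged)
2. the largest share itself, whichever of these holds it, in percent of the starting complex charged

- Sunday's: starting complex 0.10 M; incoming ligand 0.18 M; leaving ligand 0.20 M (fed, over 8.0 min); the very flask that is asked about, followed so far
- flask: starting complex 0.10 M; incoming ligand 0.180 M; leaving ligand 0.200 M (fed, over 8.0 min); time 1.0 h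

Sunday's run (percent of the starting complex charged)

| time / min | side product B / % | complex with one exchanged / % | starting complex / % | complex with two exchanged / % | side product A / % | complex with three exchanged / % |
|---|---|---|---|---|---|---|
| 0.667 | 5.9 | 5.5 | 87.0 | 1.6 | 3.3 | 0.3 |
| 1.33 | 16.5 | 9.9 | 68.4 | 0.5 | 3.6 | 0.8 |
| 2.00 | 27.5 | 13.2 | 52.2 | 0.8 | 5.6 | 1.4 |
| 3.00 | 45.0 | 11.4 | 32.0 | 2.1 | 8.6 | 0.8 |
| 4.00 | 56.3 | 12.3 | 20.8 | 2.7 | 10.4 | 0.4 |
| 5.00 | 64.7 | 11.4 | 9.8 | 2.8 | 12.0 | 0 |

(scatter of a reading: 1 percentage point)

- percent here means starting complex units held: one side product A counts as two
- the numbers in the tables scatter with a standard deviation of 1 percentage point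

The reckoner proposed following one molecule of starting complex to its end, in side product B or side product A. Between 2.00 min and 5.00 min, side product B took the fraction 0.853 of what reached either end. She named this reading, a selectivity with 1 point of scatter on each figure, the capture chance.

She noted that complex with one exchanged stood lower at 5.00 min than at 2.00 min. So she took the exchanged complexes as waiting, not finished, and pooled them with the starting complex, giving 24.0 % of the charge at 5.00 min. Reckoned at the pace of those minutes, the pool lasts 1.65 min, shorter than 1.0 h. Sending it through the fork, she put side product B at 85.2 %.

The forecaster named side product B at 75 %, arguing that “The remaining 10% of starting complex should therefore go mostly to B”. The reckoner stood 10 points higher, her pool holding the exchanged complexes as well.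

The flask gives side product B at 85.5 %, with side product A at 11.9 %.

    starting complex + incoming ligand ⇌ leaving ligand + complex with one exchanged (K = 0.650, k = 0.0120 /M/s)
    complex with one exchanged + incoming ligand ⇌ leaving ligand + complex with two exchanged (K = 3.10, k = 0.00870 /M/s)
    complex with two exchanged + incoming ligand ⇌ leaving ligand + complex with three exchanged (K = 7.40, k = 0.0210 /M/s)
    starting complex + complex with one exchanged → side product A (k = 0.0430 /M/s)
    leaving ligand + starting complex → side product B (k = 0.140 /M/s)
    incoming ligand → decomposed reagent (k = 0.00230 /s)

At 1.0 h the ends of this flask give a capture chance of 0.878. By the equations, side product B forms from leaving ligand and starting complex, side product A from starting complex and complex with one exchanged, so at equal leaving ligand and an equal fraction of the charge in complex with one exchanged, the odds of capture go inversely with the starting complex charged. Taking those two as equal in the neighbouring flask with 0.040 M of starting complex, as an estimate, Sunday's odds of 5.81 become 14.5, a capture chance of 0.935. That neighbouring flask ends with side product A at 5.20 % and side product B at 92.2 %, a capture chance of 0.947.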